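**Plan**

- Rings: A = 5-aryloxy-3,4-dihydroxyphenyl (CH2 at C1), B = para-phenylene, C = 2-aryloxy-3,4-dihydroxyphenyl (CH2 at C1), D = ortho-phenylene. The macrocycle is 17-membered and the target has no stereocentre.
- Enabling feature: the ethano bridge between ring B C4 (para to the ether oxygen) and ring C C1 is a two-carbon unit with an aryl carbon at each end. At the ethene oxidation level it comes out as one C2 piece and leaves two aryl iodides, an open one on ring B and one beside the bulky aryloxy group on ring C.
- Cuts, in order: the four O–CH3 bonds and the bridge alkene (adjustment); ring B C4–CH= and ring C C1–CH= (double Stille, opens the macrocycle); the CH2–CH2 bond of the A–D bridge (Wittig, then diimide); the B–O bond to ring A (Chan–Lam) and the D–O bond to ring C (SNAr); the ring C carbon–iodine bond (directed ortho-lithiation).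
- Forward: ring C iodophenol, then the C–D aldehyde; ring A phenol to the A–B phosphonium salt; Wittig and diimide join the chain; the only ring formed, the macrocycle, closes in the stitching step; hydrogenation and demethylation finish.
- Stereochemistry: only alkene geometry arises (E from the distannane, E/Z from the Wittig), and both alkenes are reduced.

Key step: step 10

Remark: the four phenols are carried as methyl ethers throughout, and trans-1,2-bis(tributylstannyl)ethene is taken as a purchased reagent.

**Route**

Step 1
Reactants: 1 2,3-dimethoxyphenol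
Product: 2 1,2-dimethoxy-3-(methoxymethoxy)benzene
Conditions: MOMCl, K2CO3, acetone, 0 °C to rt
Reagents that add atoms: chloromethyl methyl ether (MOMCl), COCCl
Why: Williamson-type O-alkylation of the phenoxide gives the MOM acetal, which protects the phenol and supplies the chelating director needed for the next step.

Step 2
Reactants: 2 1,2-dimethoxy-3-(methoxymethoxy)benzene
Product: 4 1-iodo-3,4-dimethoxy-2-(methoxymethoxy)benzene, via aryllithium 3 (not isolated)
Conditions: n-BuLi, THF, 0 °C; then ICH2CH2I, −78 °C to rt
Reagents that add atoms: 1,2-diiodoethane, ICCI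
Why: Directed ortho-metalation, in which the OMOM group outranks methoxy as director so that lithiation occurs at the free position next to it, and the aryllithium is iodinated by 1,2-diiodoethane with loss of ethene.

Step 3
Reactants: 4 1-iodo-3,4-dimethoxy-2-(methoxymethoxy)benzene
Product: 5 6-iodo-2,3-dimethoxyphenol
Conditions: conc. HCl (cat.), MeOH, 50 °C
Reagents that add atoms: none
Why: Acid-catalysed acetal methanolysis removes the MOM group, while the methyl ethers and the aryl iodide are inert to dilute acid.

Step 4
Reactants: 5 6-iodo-2,3-dimethoxyphenol; 6 2-fluorobenzaldehyde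
Product: 7 2-(6-iodo-2,3-dimethoxyphenoxy)benzaldehyde
Conditions: K2CO3, DMAc, 130 °C
Reagents that add atoms: none
Why: Nucleophilic aromatic substitution (SNAr) in which the ortho-formyl group stabilises the Meisenheimer adduct and fluoride leaves, and without a transition metal the carbon–iodine bond is not touched.

Step 5
Reactants: 8 3-hydroxy-4,5-dimethoxybenzaldehyde; 9 4-iodophenylboronic acid
Product: 10 3-(4-iodophenoxy)-4,5-dimethoxybenzaldehyde
Conditions: Cu(OAc)2 (20 mol %), pyridine, 4 Å MS, CH2Cl2, O2 (1 atm), rt
Reagents that add atoms: none
Why: Chan–Lam coupling, in which the aryl group passes from boron to divalent copper and, after oxidation to trivalent copper, the aryl copper phenoxide eliminates the diaryl ether at room temperature, where the aryl iodide does not react with copper.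

Step 6
Reactants: 10 3-(4-iodophenoxy)-4,5-dimethoxybenzaldehyde
Product: 11 [3-(4-iodophenoxy)-4,5-dimethoxyphenyl]methanol
Conditions: NaBH4, MeOH/THF, 0 °C
Reagents that add atoms: none
Why: Borohydride reduction of an aromatic aldehyde, which leaves the aryl iodide and the ethers alone.

Step 7
Reactants: 11 [3-(4-iodophenoxy)-4,5-dimethoxyphenyl]methanol
Product: 12 {[3-(4-iodophenoxy)-4,5-dimethoxyphenyl]methyl}triphenylphosphonium bromide
Conditions: PPh3·HBr, MeCN, reflux
Reagents that add atoms: triphenylphosphine hydrobromide, c1ccc(cc1)[PH+](c1ccccc1)c1ccccc1.[Br-]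
Why: Phosphonium salt formation directly from a benzylic alcohol, in which the para-methoxy-stabilised benzylic position is converted in situ to the bromide and alkylates triphenylphosphine in the same operation.

Step 8
Reactants: 12 {[3-(4-iodophenoxy)-4,5-dimethoxyphenyl]methyl}triphenylphosphonium bromide; 7 2-(6-iodo-2,3-dimethoxyphenoxy)benzaldehyde
Product: 14 1-iodo-2-{2-[2-[3-(4-iodophenoxy)-4,5-dimethoxyphenyl]ethenyl]phenoxy}-3,4-dimethoxybenzene (E/Z mixture), via phosphonium ylide 13 (not isolated)
Conditions: KOtBu, THF, 0 °C; then 7, 0 °C to rt
Reagents that add atoms: none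
Why: Wittig olefination with a semi-stabilised benzylic ylide, generated with an alkoxide instead of an alkyllithium so that no halogen–metal exchange occurs at either iodide, and the alkene geometry is irrelevant because the double bond is reduced next.

Step 9
Reactants: 14 1-iodo-2-{2-[2-[3-(4-iodophenoxy)-4,5-dimethoxyphenyl]ethenyl]phenoxy}-3,4-dimethoxybenzene (E/Z mixture)
Product: 15 1-iodo-2-{2-[2-[3-(4-iodophenoxy)-4,5-dimethoxyphenyl]ethyl]phenoxy}-3,4-dimethoxybenzene (open-chain bis-iodide, iodo-B–O–A–CH2CH2–D–O–C-iodo)
Conditions: TsNHNH2, NaOAc, DME/H2O, reflux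
Reagents that add atoms: none
Why: Diimide reduction, a concerted syn transfer of two hydrogens to the C=C bond that, unlike hydrogenation over palladium, cannot hydrogenolyse the two carbon–iodine bonds.

Step 10
Reactants: 15 1-iodo-2-{2-[2-[3-(4-iodophenoxy)-4,5-dimethoxyphenyl]ethyl]phenoxy}-3,4-dimethoxybenzene; 16 trans-1,2-bis(tributylstannyl)ethene
Product: 18 tetra-O-methyl macrocyclic E-stilbene (17-membered ring A–CH2CH2–D–O–C–CH=CH–B–O–A, E double bond between ring B C4 and ring C C1), via styrylstannane 17 (not isolated)
Conditions: Pd2(dba)3·CHCl3 (10 mol %), AsPh3 (40 mol %), DMF, 70 °C; 15 and 16 (1.0 equiv each) added together by syringe pump, 1 mM final concentration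
Reagents that add atoms: none
Why: Zerovalent palladium inserts first into the unhindered carbon–iodine bond of ring B, the arylpalladium iodide takes one vinyl carbon from tin with retention of the E geometry and reductive elimination gives styrylstannane 17; oxidative addition at the ring C iodide of 17, intramolecular transmetalation from the remaining stannyl group and reductive elimination then form the second aryl–vinyl bond. The closest known reaction type is the Stille coupling of aryl iodides with alkenylstannanes, applied twice to the 1,2-distannylethene as in stitching macrocyclisations of bis-iodides and in the double arylation of this distannane to stilbenes. The 17-membered ring closes in the second coupling by intramolecular C(sp2)–C(sp2) bond formation between ring C C1 and the stannylated vinyl carbon, an end-to-end macrocyclisation through a palladacycle. No stereocentre is formed, and the E geometry of the alkene is fixed by the reagent and carried through both transmetalations. The step needs one linchpin per substrate and ring closure in preference to chain growth: the para iodide of ring B should react faster than the ring C iodide ortho to the aryloxy group, so each molecule is capped at ring B before ring C engages, and slow co-addition to 1 mM keeps the styrylstannane from meeting a second molecule.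

Step 11
Reactants: 18 tetra-O-methyl macrocyclic E-stilbene
Product: 19 tetra-O-methyl ether of the target (saturated 17-membered macrocycle)
Conditions: H2 (1 atm), Pd/C (10 % Pd), EtOAc, rt
Reagents that add atoms: none
Why: Heterogeneous catalytic hydrogenation saturates the stilbene double bond, and with both iodides already consumed no group open to hydrogenolysis remains.

Step 12
Reactants: 19 tetra-O-methyl ether of the target
Product: 20 CNP0114693.0 (macrocyclic bis(bibenzyl) tetraphenol with catechols on rings A and C)
Conditions: BBr3, CH2Cl2, −78 °C to rt; then H2O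
Reagents that add atoms: none
Why: Lewis-acid ether cleavage, in which BBr3 complexes each methoxy oxygen and bromide attacks the methyl carbon (SN2), while the diaryl ether bonds have no sp3 carbon to attack and survive, and hydrolysis of the aryl borates frees both catechols.

**Compound list**

1 | 2,3-dimethoxyphenol | COc1cccc(O)c1OC | starting material
2 | 1,2-dimethoxy-3-(methoxymethoxy)benzene | COCOc1cccc(OC)c1OC | intermediate
3 | [3,4-dimethoxy-2-(methoxymethoxy)phenyl]lithium | [Li]c1ccc(OC)c(OC)c1OCOC | intermediate
4 | 1-iodo-3,4-dimethoxy-2-(methoxymethoxy)benzene | COCOc1c(I)ccc(OC)c1OC | intermediate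
5 | 6-iodo-2,3-dimethoxyphenol | COc1ccc(I)c(O)c1OC | intermediate
6 | 2-fluorobenzaldehyde | O=Cc1ccccc1F | starting material
7 | 2-(6-iodo-2,3-dimethoxyphenoxy)benzaldehyde | O=Cc1ccccc1Oc1c(I)ccc(OC)c1OC | intermediate
8 | 3-hydroxy-4,5-dimethoxybenzaldehyde | COc1cc(C=O)cc(O)c1OC | starting material
9 | 4-iodophenylboronic acid | OB(O)c1ccc(I)cc1 | starting material
10 | 3-(4-iodophenoxy)-4,5-dimethoxybenzaldehyde | COc1cc(C=O)cc(Oc2ccc(I)cc2)c1OC | intermediate
11 | [3-(4-iodophenoxy)-4,5-dimethoxyphenyl]methanol | COc1cc(CO)cc(Oc2ccc(I)cc2)c1OC | intermediate
12 | {[3-(4-iodophenoxy)-4,5-dimethoxyphenyl]methyl}triphenylphosphonium bromide | COc1cc(C[P+](c2ccccc2)(c2ccccc2)c2ccccc2)cc(Oc2ccc(I)cc2)c1OC.[Br-] | intermediate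
13 | {[3-(4-iodophenoxy)-4,5-dimethoxyphenyl]methylidene}triphenylphosphorane (ylide of 12) | COc1cc(C=P(c2ccccc2)(c2ccccc2)c2ccccc2)cc(Oc2ccc(I)cc2)c1OC | intermediate
14 | 1-iodo-2-{2-[2-[3-(4-iodophenoxy)-4,5-dimethoxyphenyl]ethenyl]phenoxy}-3,4-dimethoxybenzene, E/Z mixture | COc1cc(C=Cc2ccccc2Oc2c(I)ccc(OC)c2OC)cc(Oc2ccc(I)cc2)c1OC | intermediate
15 | 1-iodo-2-{2-[2-[3-(4-iodophenoxy)-4,5-dimethoxyphenyl]ethyl]phenoxy}-3,4-dimethoxybenzene (open-chain bis-iodide) | Ic1ccc(cc1)Oc1cc(cc(OC)c1OC)CCc1ccccc1Oc1c(I)ccc(OC)c1OC | intermediate
16 | trans-1,2-bis(tributylstannyl)ethene | CCCC[Sn](CCCC)(CCCC)/C=C/[Sn](CCCC)(CCCC)CCCC | starting material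
17 | styrylstannane: 15 in which the ring B iodide is replaced by an (E)-2-(tributylstannyl)ethenyl group, ring C iodide intact | CCCC[Sn](CCCC)(CCCC)/C=C/c1ccc(cc1)Oc1cc(cc(OC)c1OC)CCc1ccccc1Oc1c(I)ccc(OC)c1OC | intermediate
18 | tetra-O-methyl macrocyclic E-stilbene (E alkene between ring B C4 and ring C C1) | COc1cc2cc(c1OC)Oc1ccc(cc1)/C=C/c1ccc(OC)c(OC)c1Oc1ccccc1CC2 | intermediate
19 | tetra-O-methyl ether of the target (saturated macrocycle) | COc1cc2cc(c1OC)Oc1ccc(cc1)CCc1ccc(OC)c(OC)c1Oc1ccccc1CC2 | intermediate
20 | CNP0114693.0, macrocyclic bis(bibenzyl) tetraphenol | Oc1cc2cc(c1O)Oc1ccc(cc1)CCc1ccc(O)c(O)c1Oc1ccccc1CC2 | target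

**Step count and risks**

Total steps: 12. Longest linear sequence: 9 steps (steps 1–4, then 8–12); the ring A–B branch (steps 5–7) joins at step 8.

Steps most likely to fail:

1. Step 10 (double Stille macrocyclisation). Chain growth may outrun ring closure if the ring C iodide of one molecule meets the styrylstannane of another. A slow second oxidative addition next to the aryloxy group may also let the stannane protodestannylate or homocouple. Fallback from 15: a twofold Stille vinylation with tributyl(vinyl)tin (Pd(PPh3)4, toluene, 100 °C) should give 1-ethenyl-2-{2-[2-[3-(4-ethenylphenoxy)-4,5-dimethoxyphenyl]ethyl]phenoxy}-3,4-dimethoxybenzene F1. Both iodides are used alike there, so no discrimination between them is needed. Ring-closing metathesis with second-generation Grubbs catalyst in dilute toluene at 80 °C should then close the same 17-membered ring at the central C=C with loss of ethene, and the route is rejoined at 18. Should the ring prefer the cis alkene, the macrocyclic Z-stilbene F2 would form instead and be hydrogenated as in step 11, so that the route is rejoined at 19.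

2. Step 4 (SNAr of the iodophenol). Attack of the phenoxide flanked by iodine and methoxy may be slow, and prolonged heating may let the aldehyde disproportionate or condense. Fallback from 1: the order is inverted. SNAr of the less hindered phenol 1 with 6 (K2CO3, DMAc, 110 °C) should give 2-(2,3-dimethoxyphenoxy)benzaldehyde F3. Electrophilic iodination (N-iodosuccinimide, cat. CF3CO2H, MeCN, rt) should then occur on the electron-rich ring para to the 3-methoxy group, which is the position ortho to the aryloxy oxygen; the formyl-bearing ring is deactivated. After removal of any regioisomer the route is rejoined at 7.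

3. Step 5 (Chan–Lam coupling). Transfer of the aryl group to copper and C–O bond formation may be slow with the electron-poor, ortho-methoxy phenol, so that protodeboronation and oxidative homocoupling consume the boronic acid. Fallback from 8: Ullmann etherification with a fourfold excess of 1,4-diiodobenzene (CuCl, 2,2,6,6-tetramethylheptane-3,5-dione, Cs2CO3, NMP, 110 °C) should give the mono-ether by statistical control and rejoins the route at 10. This detour makes no compound outside the list (none F0).

Further compounds
F1 | step 10 | 1-ethenyl-2-{2-[2-[3-(4-ethenylphenoxy)-4,5-dimethoxyphenyl]ethyl]phenoxy}-3,4-dimethoxybenzene | C=Cc1ccc(cc1)Oc1cc(cc(OC)c1OC)CCc1ccccc1Oc1c(C=C)ccc(OC)c1OC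
F2 | step 10 | macrocyclic Z-stilbene (Z isomer of 18) | COc1cc2cc(c1OC)Oc1ccc(cc1)/C=C\c1ccc(OC)c(OC)c1Oc1ccccc1CC2
F3 | step 4 | 2-(2,3-dimethoxyphenoxy)benzaldehyde | O=Cc1ccccc1Oc1cccc(OC)c1OC
F0 | step 5 | none | none
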